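The synthesis hinges on disconnecting C2–C3. In the target the 3(2H)-furanone ring (O, C3, C2, C1, C10) is an ether bridge C10–O–C3 across the ten-membered carbocycle C1–C10. The key step exploits this bridge. C3 can begin as the carbonyl of a nine-membered (Z)-enoate lactone on O10, with C1/C2 as an acetyl group on C10. Enolisation at C2, acylation by C3 and loss of water forge one C–C bond that completes furanone and carbocycle together. The precursor also carries the cis-fused γ-lactone, the C8/C9 acetonide, and C11/C13 as a spiro-epoxide, the base-stable form of the chlorohydrin.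

Key step: step 17

Remark: germacrane numbers are used from the start. C7–C10 come from the tartrate, C1/C2 from the alkyne, C11–C13 from methyl acrylate, C5/C6 from glyceraldehyde, and C3/C4 with the C4 methyl from the phosphonopropionate. CIP letters change along the route only where substituent priorities change.
Remark: the C7 carbinol of the Morita–Baylis–Hillman adduct and its acetate, the phosphonate carbon C4, the lactol carbon C12 and the hemiketal carbon C3 are epimer mixtures, and each of these centres is erased later.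
Remark: one new bond adds one ring to the count. The furanone is new, and the all-carbon ten-membered circuit grows out of the nine-membered lactone circuit, which survives as the oxygen-bridged path.

Step 1
Reactants: 1 dimethyl 2,3-O-isopropylidene-L-tartrate
Product: 2 bis-Weinreb amide (4R,5R)-N4,N5-dimethoxy-N4,N5,2,2-tetramethyl-1,3-dioxolane-4,5-dicarboxamide
Conditions: MeNH(OMe)·HCl, iPrMgCl, THF, −20 to 0 °C
Reagents that add atoms: N,O-dimethylhydroxylamine hydrochloride, CNOC.Cl
Why: Weinreb amide formation by aminolysis of both esters with the chloromagnesium amide of MeNH(OMe); C8 and C9 come unchanged from L-tartaric acid and the trans-dioxolane has no drive to epimerise.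

Step 2
Reactants: 2 bis-Weinreb amide; 3 ethynyl(trimethyl)silane
Product: 5 mono-ynone (4R,5R)-N-methoxy-N,2,2-trimethyl-5-[3-(trimethylsilyl)prop-2-ynoyl]-1,3-dioxolane-4-carboxamide, via lithium acetylide 4 (not isolated)
Conditions: 3, n-BuLi, THF, −78 °C; then 2 (one equivalent of 4), −78 to −40 °C; cold aq NH4Cl
Reagents that add atoms: none
Why: Weinreb ketone synthesis on a C2-symmetric substrate: both termini are equivalent, the chelated tetrahedral adduct survives until the quench and its charge slows a second attack, so one equivalent of 4 should stop at the mono-ynone that carries C1 and C2.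

Step 3
Reactants: 5 mono-ynone
Product: 6 tertiary carbinol (4R,5R)-5-[(2S)-2-hydroxy-4-(trimethylsilyl)but-3-yn-2-yl]-N-methoxy-N,2,2-trimethyl-1,3-dioxolane-4-carboxamide
Conditions: MeMgBr, CH2Cl2/Et2O, −78 °C; aq NH4Cl
Reagents that add atoms: methylmagnesium bromide, C[Mg]Br
Why: Chelation-controlled (Cram chelate) Grignard 1,2-addition to an α-alkoxy ketone: magnesium ties O9 to the carbonyl oxygen, ring carbon C8 blocks one face and methyl enters from the H9 side, which sets C10 as in the target precisely because the alkyne is added first and methyl last, while the ketone outruns the Weinreb amide at −78 °C.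

Step 4
Reactants: 6 tertiary carbinol
Product: 7 aldehyde (4R,5R)-5-[(2S)-2-hydroxy-4-(trimethylsilyl)but-3-yn-2-yl]-2,2-dimethyl-1,3-dioxolane-4-carbaldehyde
Conditions: iBu2AlH (2.5 equiv), THF, −78 °C; aq potassium sodium tartrate
Reagents that add atoms: none
Why: Weinreb amide reduction stops at the aluminium-chelated hemiaminal and releases the aldehyde only on work-up, and the trans relation of C7 and C10 on the dioxolane keeps the free C10 hydroxyl from closing a lactol.

Step 5
Reactants: 7 aldehyde; 8 methyl acrylate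
Product: 9 Morita–Baylis–Hillman adduct methyl 2-{hydroxy[(4S,5R)-5-[(2S)-2-hydroxy-4-(trimethylsilyl)but-3-yn-2-yl]-2,2-dimethyl-1,3-dioxolan-4-yl]methyl}prop-2-enoate (C7 epimers)
Conditions: DABCO, neat 8, rt
Reagents that add atoms: none
Why: The Morita–Baylis–Hillman reaction, favoured by the inductively activated α-alkoxy aldehyde, brings in C11–C13; the new C7 carbinol centre is left uncontrolled because step 7 turns C7 into an sp2 carbon.

Step 6
Reactants: 9 Morita–Baylis–Hillman adduct
Product: 10 C7 acetate of 9 (C7 epimers)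
Conditions: Ac2O, pyridine, DMAP (cat.), CH2Cl2, 0 °C
Reagents that add atoms: acetic anhydride, CC(=O)OC(C)=O
Why: Acetylation discriminates the secondary allylic alcohol from the hindered tertiary C10 hydroxyl, which stays free and therefore never needs a protecting group.

Step 7
Reactants: 10 acetate
Product: 11 (E)-allylboronate methyl (2E)-3-[(4S,5R)-5-[(2S)-2-hydroxy-4-(trimethylsilyl)but-3-yn-2-yl]-2,2-dimethyl-1,3-dioxolan-4-yl]-2-[(4,4,5,5-tetramethyl-1,3,2-dioxaborolan-2-yl)methyl]prop-2-enoate (C8 cis to CH2B)
Conditions: B2pin2, Pd2(dba)3 (cat.), toluene, 50 °C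
Reagents that add atoms: bis(pinacolato)diboron, CC1(C)OB(OC1(C)C)B1OC(C)(C)C(C)(C)O1
Why: Palladium-catalysed allylic borylation (Miyaura type): zerovalent palladium ionises the acetate, the acetate-activated diboron transmetallates and boron ends at the open terminus C13, giving the conjugated trisubstituted alkene in its stable geometry (ester trans to C8), while the silyl cap keeps the alkyne out of the catalysis.

Step 8
Reactants: 12 (R)-solketal
Product: 13 (S)-2,2-dimethyl-1,3-dioxolane-4-carbaldehyde
Conditions: (COCl)2, DMSO, Et3N, CH2Cl2, −78 °C; used crude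
Reagents that add atoms: none
Why: Swern oxidation at low temperature gives the α-alkoxy aldehyde without racemisation, and fresh preparation avoids its oligomerisation on storage.

Step 9
Reactants: 11 (E)-allylboronate; 13 (S)-glyceraldehyde acetonide
Product: 15 cis-α-methylene-γ-butyrolactone (5S,6R,7R,8S,9R,10S) bearing the glyceraldehyde dioxolane on C6 and the tartrate dioxolane on C7, via open-chain borate 14 (not isolated)
Conditions: 13 (3 equiv), toluene, 70 °C
Reagents that add atoms: none
Why: Thermal allylboration through a closed chair transition state followed by lactonisation: C8, cis to CH2B, sits axial so that C6–O and C7–C8 come out syn and the lactone cis; the absolute sense follows from Felkin–Anh (anti) attack on 13, which is strong for boronates of this Z-crotyl type, and is reinforced by allylic 1,3-strain in 11, which turns H8 toward CH2B and leaves open the face anti to the bulky C9 branch.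

Step 10
Reactants: 15 α-methylene lactone
Product: 17 alkynyl triol (5S,6R,7S,8S,9R,10S) with free C6 C10 C12 hydroxyls and the C11=C13 methylene, via silylated triol 16 (not isolated)
Conditions: iBu2AlH (5 equiv), CH2Cl2, −78 to 0 °C; aq potassium sodium tartrate; crude 16, K2CO3 (cat.), MeOH, rt
Reagents that add atoms: none
Why: 1,2-Reduction of the enoate-type lactone by iBu2AlH gives the 2-methylene-1,4-diol, and base-catalysed methanolysis of the C–Si bond is placed here because nothing base-sensitive is present; no stereocentre is touched.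

Step 11
Reactants: 17 alkynyl triol
Product: 18 epoxy triol (5S,6R,7S,8S,9R,10S,11R) with the C11/C13 oxirane
Conditions: Ti(OiPr)4 (cat.), D-(−)-diisopropyl tartrate (cat.), t-BuOOH, 4 Å MS, CH2Cl2, −20 °C
Reagents that add atoms: tert-butyl hydroperoxide, CC(C)(C)OO
Why: Sharpless asymmetric epoxidation of the 2-substituted primary allylic alcohol: with the D-(−)-tartrate the oxygen is delivered to the face that places C11–O syn to C8, a reagent-controlled result chosen because osmylation or peracid attack on lactone 15 would come from the open face anti to C8 and give the C11 epimer.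

Step 12
Reactants: 18 epoxy triol
Product: 20 spiro-epoxy γ-lactone (5S,6R,7R,8S,9R,10S,11S) with free C10 hydroxyl, via epoxy lactol 19 (not isolated)
Conditions: TEMPO (cat.), PhI(OAc)2 (2.5 equiv), CH2Cl2, rt
Reagents that add atoms: none
Why: TEMPO/PhI(OAc)2 oxidative lactonisation of a 1,4-diol: the oxoammonium salt takes only the primary C12 alcohol, the aldehyde is captured by the C6 hydroxyl as lactol 19 and oxidised again, and the tertiary alcohol, alkyne and epoxide are inert.

Step 13
Reactants: 20 spiro-epoxy lactone; 21 2-(diethoxyphosphoryl)propanoic acid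
Product: 22 C10 2-(diethoxyphosphoryl)propanoate of 20 (C4 epimers)
Conditions: DCC, DMAP (cat.), CH2Cl2, 0 °C to rt
Reagents that add atoms: none
Why: Steglich esterification: activated phosphono acids react through a small ketene-like acyl donor that the slim tertiary propargylic alcohol, the only free hydroxyl of 20, can reach.

Step 14
Reactants: 22 phosphonate ester
Product: 24 C5 aldehyde (6R,7R,8S,9R,10S,11S; C4 epimers), via terminal diol 23 (not isolated)
Conditions: H5IO6 (1.3 equiv), EtOAc, 0 °C to rt; used at once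
Reagents that add atoms: none
Why: One-pot acetal hydrolysis and glycol cleavage by periodic acid: the terminal acetonide opens first and its diol is cut to the aldehyde, the internal trans-acetonide is slower, the epoxide is deactivated by the adjacent lactone carbonyl, and the acidic medium does not enolise C6.

Step 15
Reactants: 24 phosphonate aldehyde
Product: 25 nine-membered (Z)-enoate lactone (4Z,6S,7S,8S,9R,10S,11S) bearing the C10 ethynyl group
Conditions: LiCl, iPr2NEt, MeCN, high dilution (slow addition of 24), rt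
Reagents that add atoms: none
Why: Intramolecular Horner–Wadsworth–Emmons reaction under Masamune–Roush conditions: the cis-lactone and the trans-dioxolane hold both ends on one side, reversible addition under the mild base funnels material through the only adduct whose alkene the nine-membered ring should tolerate (Z), and the alkyne stands in for the acetyl group because a phosphonate ester of an α-hydroxy ketone would olefinate its own ketone to a butenolide.

Step 16
Reactants: 25 ethynyl lactone
Product: 26 nine-membered (Z)-enoate lactone (4Z,6S,7S,8S,9R,10R,11S) bearing the C10 acetyl group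
Conditions: Ph3PAuCl (cat.), AgSbF6 (cat.), 1,4-dioxane/H2O, rt
Reagents that add atoms: water, O
Why: Gold-catalysed Markovnikov hydration of a terminal propargylic ester, steered by 5-exo-dig participation of the ester carbonyl, places the oxygen on C1 and releases the acetyl group only after the olefination is over.

Step 17
Reactants: 26 acetyl lactone
Product: 29 furanone-bridged ten-membered carbocycle (4Z,6S,7S,8S,9R,10R,11S) with C8/C9 acetonide and C11/C13 epoxide, via ring-expanded hydroxy diketone 27 (not isolated), via bridged hemiketal 28 (not isolated)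
Conditions: LiN(SiMe3)2 (2.5 equiv), THF, −78 to −20 °C; AcOH; PPTS (cat.), 4 Å MS, CH2Cl2, rt
Reagents that add atoms: none
Why: Proposed new method: LiN(SiMe3)2 removes a C2 proton of the acetyl group, the only kinetically acidic C–H (C4, C10 and C11 carry no hydrogen), the enolate carbon adds to the lactone carbonyl C3 four bonds away, and the tetrahedral alkoxide collapses by C3–O10 cleavage, so the nine-membered lactone expands to the ten-membered β-diketone 27, held as its enolate by the second equivalent of base. On acidification O10 returns to C3 to give hemiketal 28, which loses water to the vinylogous ester 29. The closest known reaction type is the base-induced O-to-C acyl shift and cyclodehydration of open-chain α-acyloxy ketones to 3(2H)-furanones (an intramolecular Claisen condensation), which has not been run on an acyl group that is part of a medium-ring lactone. Ring closures: the C2–C3 bond forms by a 5-(enolendo)-exo-trig attack, a mode rated unfavourable by the ring-closure rules for enolates yet operative in the open-chain cases, the same bond closes the carbocycle as a formal 10-exo-trig event whose entropy was paid when the lactone was made, and the final O10–C3 bond is a 5-exo-trig hemiketalisation. No stereocentre is created in 29 (C3 of 28 is erased) and C6–C11 are spectators. The step needs attack at C3 and not at the γ-lactone carbonyl C12 or the epoxide, which the substrate secures because C3 is reached through a five-membered transition state whereas C12 needs an eight-membered one and is shielded by fully substituted C11.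

Step 18
Reactants: 29 furanone-bridged carbocycle
Product: 30 chlorohydrin triol (4Z,6S,7R,8S,9R,10R,11R) with free C8 C9 C11 hydroxyls and C13 chloride
Conditions: aq HCl (2 M), THF, 0 °C to rt
Reagents that add atoms: hydrogen chloride, Cl
Why: Acid-promoted SN2 opening of the epoxide by chloride at primary C13, remote from the carbonyl, leaves the C11–O bond and hence C11 untouched, and the same acid hydrolyses the C8/C9 acetonide, so no separate chlorination of a neopentylic alcohol is needed.

Step 19
Reactants: 30 chlorohydrin triol; 31 angelic acid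
Product: 33 target CNP0272644.1 (4Z,6S,7S,8S,9R,10R,11R) 8-O-angelate, via mixed anhydride 32 (not isolated)
Conditions: 31, 2,4,6-Cl3C6H2COCl, Et3N (1 equiv each), toluene, rt; then 30, 75 °C
Reagents that add atoms: none
Why: Yamaguchi-type mixed-anhydride acylation without nucleophilic catalyst transfers the angeloyl group without Z-to-E isomerisation, and the bulky donor should take C8–OH because C9–OH is neopentylic (next to quaternary C10) and C11–OH is tertiary.

Compound list
1 | dimethyl (4R,5R)-2,2-dimethyl-1,3-dioxolane-4,5-dicarboxylate | COC(=O)[C@@H]1OC(C)(C)O[C@H]1C(=O)OC | starting material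
2 | (4R,5R)-N4,N5-dimethoxy-N4,N5,2,2-tetramethyl-1,3-dioxolane-4,5-dicarboxamide | CON(C)C(=O)[C@@H]1OC(C)(C)O[C@H]1C(=O)N(C)OC | intermediate
3 | ethynyl(trimethyl)silane | C#C[Si](C)(C)C | starting material
4 | lithium (trimethylsilyl)acetylide | [Li]C#C[Si](C)(C)C | intermediate
5 | mono-ynone Weinreb amide (8R,9R) | CON(C)C(=O)[C@@H]1OC(C)(C)O[C@H]1C(=O)C#C[Si](C)(C)C | intermediate
6 | tertiary propargylic alcohol Weinreb amide (8R,9R,10S) | CON(C)C(=O)[C@@H]1OC(C)(C)O[C@H]1[C@@](C)(O)C#C[Si](C)(C)C | intermediate
7 | C7 aldehyde (8R,9R,10S) | O=C[C@@H]1OC(C)(C)O[C@H]1[C@@](C)(O)C#C[Si](C)(C)C | intermediate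
8 | methyl acrylate | C=CC(=O)OC | starting material
9 | Morita–Baylis–Hillman adduct (8S,9R,10S; C7 epimers) | C=C(C(=O)OC)C(O)[C@@H]1OC(C)(C)O[C@H]1[C@@](C)(O)C#C[Si](C)(C)C | intermediate
10 | Morita–Baylis–Hillman acetate (8S,9R,10S; C7 epimers) | C=C(C(=O)OC)C(OC(C)=O)[C@@H]1OC(C)(C)O[C@H]1[C@@](C)(O)C#C[Si](C)(C)C | intermediate
11 | (E)-2-(methoxycarbonyl)allylboronate (8S,9R,10S) | COC(=O)/C(CB2OC(C)(C)C(C)(C)O2)=C/[C@@H]1OC(C)(C)O[C@H]1[C@@](C)(O)C#C[Si](C)(C)C | intermediate
12 | (R)-(2,2-dimethyl-1,3-dioxolan-4-yl)methanol | OC[C@@H]1COC(C)(C)O1 | starting material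
13 | (S)-2,2-dimethyl-1,3-dioxolane-4-carbaldehyde | O=C[C@@H]1COC(C)(C)O1 | intermediate
14 | open-chain C6 O-pinacolborate of the syn adduct (5S,6R,7S,8S,9R,10S) | COC(=O)C(=C)[C@@H]([C@@H](OB4OC(C)(C)C(C)(C)O4)[C@@H]2COC(C)(C)O2)[C@@H]3OC(C)(C)O[C@H]3[C@@](C)(O)C#C[Si](C)(C)C | intermediate
15 | cis-α-methylene-γ-butyrolactone (5S,6R,7R,8S,9R,10S) | C=C1C(=O)O[C@@H]([C@@H]2COC(C)(C)O2)[C@H]1[C@@H]3OC(C)(C)O[C@H]3[C@@](C)(O)C#C[Si](C)(C)C | intermediate
16 | silylated 2-methylene triol (5S,6R,7S,8S,9R,10S) | C=C(CO)[C@@H]([C@@H](O)[C@@H]2COC(C)(C)O2)[C@@H]3OC(C)(C)O[C@H]3[C@@](C)(O)C#C[Si](C)(C)C | intermediate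
17 | ethynyl 2-methylene triol (5S,6R,7S,8S,9R,10S) | C=C(CO)[C@@H]([C@@H](O)[C@@H]2COC(C)(C)O2)[C@@H]3OC(C)(C)O[C@H]3[C@@](C)(O)C#C | intermediate
18 | epoxy triol (5S,6R,7S,8S,9R,10S,11R) | OC[C@@]4(CO4)[C@@H]([C@@H](O)[C@@H]2COC(C)(C)O2)[C@@H]3OC(C)(C)O[C@H]3[C@@](C)(O)C#C | intermediate
19 | epoxy lactol (C12 epimers) | OC1O[C@@H]([C@@H]2COC(C)(C)O2)[C@@H]([C@@H]3OC(C)(C)O[C@H]3[C@@](C)(O)C#C)[C@]14CO4 | intermediate
20 | spiro-epoxy γ-lactone with free C10 hydroxyl (5S,6R,7R,8S,9R,10S,11S) | O=C1O[C@@H]([C@@H]2COC(C)(C)O2)[C@@H]([C@@H]3OC(C)(C)O[C@H]3[C@@](C)(O)C#C)[C@]14CO4 | intermediate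
21 | 2-(diethoxyphosphoryl)propanoic acid | CCOP(=O)(OCC)C(C)C(=O)O | starting material
22 | C10 phosphonopropanoate (C4 epimers) | O=C1O[C@@H]([C@@H]2COC(C)(C)O2)[C@@H]([C@@H]3OC(C)(C)O[C@H]3[C@@](C)(OC(=O)C(C)P(=O)(OCC)OCC)C#C)[C@]14CO4 | intermediate
23 | terminal diol (5S; C4 epimers) | O=C1O[C@@H]([C@@H](O)CO)[C@@H]([C@@H]3OC(C)(C)O[C@H]3[C@@](C)(OC(=O)C(C)P(=O)(OCC)OCC)C#C)[C@]14CO4 | intermediate
24 | C5 aldehyde phosphonate (6R,7R,8S,9R,10S,11S; C4 epimers) | O=C1O[C@@H](C=O)[C@@H]([C@@H]3OC(C)(C)O[C@H]3[C@@](C)(OC(=O)C(C)P(=O)(OCC)OCC)C#C)[C@]14CO4 | intermediate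
25 | nine-membered (Z)-enoate lactone, C10 ethynyl (4Z,6S,7S,8S,9R,10S,11S) | CC1(C)O[C@H]2[C@@H]3[C@H](/C=C(/C)C(=O)O[C@@](C)(C#C)[C@@H]2O1)OC(=O)[C@@]3(O4)C4 | intermediate
26 | nine-membered (Z)-enoate lactone, C10 acetyl (4Z,6S,7S,8S,9R,10R,11S) | CC1(C)O[C@H]2[C@@H]3[C@H](/C=C(/C)C(=O)O[C@@](C)(C(C)=O)[C@@H]2O1)OC(=O)[C@@]3(O4)C4 | intermediate
27 | ten-membered 10-hydroxy-1,3-dione (4Z,6S,7S,8S,9R,10R,11S) | CC1(C)O[C@H]2[C@@H]3[C@H](/C=C(/C)C(=O)CC(=O)[C@](C)(O)[C@@H]2O1)OC(=O)[C@@]3(O4)C4 | intermediate
28 | bridged C3 hemiketal (C3 epimers) | CC1(C)O[C@H]2[C@@H]3[C@H](/C=C(/C)C5(O)CC(=O)[C@](C)(O5)[C@@H]2O1)OC(=O)[C@@]3(O4)C4 | intermediate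
29 | furanone-bridged carbocycle, acetonide epoxide (4Z,6S,7S,8S,9R,10R,11S) | CC1(C)O[C@H]2[C@@H]3[C@H](/C=C(/C)C5=CC(=O)[C@](C)(O5)[C@@H]2O1)OC(=O)[C@@]3(O4)C4 | intermediate
30 | 8,9,11-triol 13-chloride (4Z,6S,7R,8S,9R,10R,11R) | O[C@H]1[C@@H]2[C@H](/C=C(/C)C3=CC(=O)[C@](C)(O3)[C@@H]1O)OC(=O)[C@@]2(O)CCl | intermediate
31 | angelic acid, (Z)-2-methylbut-2-enoic acid | C/C=C(/C)C(=O)O | starting material
32 | angelic 2,4,6-trichlorobenzoic anhydride | C/C=C(/C)C(=O)OC(=O)c1c(Cl)cc(Cl)cc1Cl | intermediate
33 | CNP0272644.1 (4Z,6S,7S,8S,9R,10R,11R) | C/C=C(/C)C(=O)O[C@H]1[C@@H]2[C@H](/C=C(/C)C3=CC(=O)[C@](C)(O3)[C@@H]1O)OC(=O)[C@@]2(O)CCl | target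

Total step count: 19. Longest linear sequence: 18 steps (1 to 33 through steps 1–7 and 9–19).

Steps most likely to fail

Step 17.
- What may go wrong: the enolate may not reach a workable trajectory on C3 inside the constrained lactone (enolendo geometry). Proton transfer, γ-deprotonation at C6 or wandering of the released alkoxide could then take over.
- Fallback: it sets out from 20, returns at 29, and swaps the order of events using known chemistry only.
- Esterification of 20 with methacrylic anhydride (DMAP, Et3N) gives the C10 methacrylate F1.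
- Gold-catalysed hydration as in step 16 gives the α-(methacryloyloxy) methyl ketone F2.
- LiN(SiMe3)2 followed by acid, the established open-chain acyl shift and cyclodehydration, gives the 5-isopropenyl-3(2H)-furanone F3.
- H5IO6 unmasks the C5 aldehyde F4.
- Wittig methylenation (Ph3P=CH2, −78 °C) gives the C6 vinyl lactone F5.
- Ring-closing metathesis with the second-generation Hoveyda–Grubbs catalyst in hot dilute toluene joins C4 and C5 and delivers 29.

Step 15.
- What may go wrong: intermolecular olefination to oligomers may outrun closure of the medium ring, and the slow reaction gives time for base-induced epimerisation at C6.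
- Fallback: it sets out from 20, returns at 25, and replaces the olefination by a reductive aldol closure with a record for eight- to ten-membered lactones.
- 2-Bromopropanoyl bromide and pyridine give the C10 α-bromopropanoate F6.
- H5IO6 gives the bromo ester aldehyde F7.
- SmI2 in dilute THF (−78 to 0 °C) closes the ring by an intramolecular Reformatsky reaction to the nine-membered β-hydroxy lactone F8.
- MsCl/Et3N gives the C5 mesylate F9.
- DBU-induced E1cB elimination, limited by the ring to the Z-alkene, gives 25.

Step 19.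
- What may go wrong: discrimination between the C8 and C9 hydroxyls may be too small, acyl migration may blur it, or prolonged heating may isomerise the angeloyl group.
- Fallback: it sets out from 30, returns at 33, and moves the selection from the acylation to a slow desilylation that can be stopped at will.
- Et3SiCl and imidazole give the 8,9-bis(triethylsilyl) ether F10.
- PPTS in MeOH removes the less hindered C8 silyl group to give the 9-O-triethylsilyl ether F11.
- Excess 32 then acylates the single free secondary hydroxyl to give the 9-O-triethylsilyl 8-O-angelate F12.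
- HF·pyridine in THF gives 33.

Further compounds
F1 | step 17 | C10 methacrylate of 20 | O=C1O[C@@H]([C@@H]2COC(C)(C)O2)[C@@H]([C@@H]3OC(C)(C)O[C@H]3[C@@](C)(OC(=O)C(C)=C)C#C)[C@]14CO4
F2 | step 17 | α-(methacryloyloxy) methyl ketone | O=C1O[C@@H]([C@@H]2COC(C)(C)O2)[C@@H]([C@@H]3OC(C)(C)O[C@H]3[C@@](C)(OC(=O)C(C)=C)C(C)=O)[C@]14CO4
F3 | step 17 | 5-isopropenyl-3(2H)-furanone | O=C1O[C@@H]([C@@H]2COC(C)(C)O2)[C@@H]([C@@H]3OC(C)(C)O[C@H]3[C@@]5(C)OC(C(C)=C)=CC5=O)[C@]14CO4
F4 | step 17 | furanone C5 aldehyde | O=C1O[C@@H](C=O)[C@@H]([C@@H]3OC(C)(C)O[C@H]3[C@@]5(C)OC(C(C)=C)=CC5=O)[C@]14CO4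
F5 | step 17 | furanone C6 vinyl lactone | O=C1O[C@@H](C=C)[C@@H]([C@@H]3OC(C)(C)O[C@H]3[C@@]5(C)OC(C(C)=C)=CC5=O)[C@]14CO4
F6 | step 15 | C10 α-bromopropanoate of 20 | O=C1O[C@@H]([C@@H]2COC(C)(C)O2)[C@@H]([C@@H]3OC(C)(C)O[C@H]3[C@@](C)(OC(=O)C(C)Br)C#C)[C@]14CO4
F7 | step 15 | bromo ester C5 aldehyde | O=C1O[C@@H](C=O)[C@@H]([C@@H]3OC(C)(C)O[C@H]3[C@@](C)(OC(=O)C(C)Br)C#C)[C@]14CO4
F8 | step 15 | nine-membered β-hydroxy lactone | CC1(C)O[C@H]2[C@@H]3[C@H](C(O)C(C)C(=O)O[C@@](C)(C#C)[C@@H]2O1)OC(=O)[C@@]3(O4)C4
F9 | step 15 | C5 mesylate of F8 | CC1(C)O[C@H]2[C@@H]3[C@H](C(OS(C)(=O)=O)C(C)C(=O)O[C@@](C)(C#C)[C@@H]2O1)OC(=O)[C@@]3(O4)C4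
F10 | step 19 | 8,9-bis(triethylsilyl) ether of 30 | CC[Si](CC)(CC)O[C@H]1[C@@H]2[C@H](/C=C(/C)C3=CC(=O)[C@](C)(O3)[C@@H]1O[Si](CC)(CC)CC)OC(=O)[C@@]2(O)CCl
F11 | step 19 | 9-O-triethylsilyl ether of 30 | O[C@H]1[C@@H]2[C@H](/C=C(/C)C3=CC(=O)[C@](C)(O3)[C@@H]1O[Si](CC)(CC)CC)OC(=O)[C@@]2(O)CCl
F12 | step 19 | 9-O-triethylsilyl ether of 33 | C/C=C(/C)C(=O)O[C@H]1[C@@H]2[C@H](/C=C(/C)C3=CC(=O)[C@](C)(O3)[C@@H]1O[Si](CC)(CC)CC)OC(=O)[C@@]2(O)CCl
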